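**Retrosynthetic overview**
- Last bond: the C8–O ester, from the 8-hydroxy α-methylene lactone and (2S,3R)-epoxytiglic acid (tiglic acid, Sharpless epoxidation).
- Before that: α-methylenation of the lactone and reduction of a C8 ketone on the bicyclic core; ring A (oxepene, C3=C4) by ring-closing metathesis.
- Key disconnection: the C5–O bond of ring B (oxepane), by palladium-catalysed allylic C–O coupling of the tertiary C10 hydroxyl with a Morita–Baylis–Hillman (MBH) acetate.
- C8–C9 bond: East lactone aldehyde (from (S)-5-(hydroxymethyl)furanone by dithiane 1,4-addition and MBH reaction) plus West β-oxido organocerium (from methallyl alcohol by Sharpless epoxidation and allyl cuprate opening).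
- Ring order: γ-lactone (present in the starting butenolide), then ring B, then ring A.

Assumption: the target is taken exactly as drawn in the SMILES; locants C1–C15 follow germacranolide numbering (C5 and C10 carry the bridging ether oxygen, C6–O and C12 form the lactone, C13 is the exocyclic methylene, C14 the methyl on C10, C15 the ester carbon on C4).

**East fragment**

Step 1
Reactants: 1 (S)-5-(hydroxymethyl)furan-2(5H)-one
Product: 2 (S)-5-{[(triethylsilyl)oxy]methyl}furan-2(5H)-one
Conditions: TESCl, imidazole, CH2Cl2, 0 °C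
Reagents that add atoms: chlorotriethylsilane CC[Si](Cl)(CC)CC
Why: Silyl ether formation masks the primary C5 hydroxyl without touching the base-sensitive butenolide; the C6 stereocentre comes from the starting material.

Step 2
Reactants: 2 (S)-5-{[(triethylsilyl)oxy]methyl}furan-2(5H)-one
Product: 4 (4S,5S)-4-(1,3-dithian-2-yl)-5-{[(triethylsilyl)oxy]methyl}oxolan-2-one, via lithium enolate 3 (not isolated)
Conditions: 1,3-dithiane, n-BuLi, THF, −30 °C; HMPA, −78 °C; then 2; AcOH quench
Reagents that add atoms: 1,3-dithiane C1CSCSC1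
Why: Conjugate (1,4-) addition of the dithiane acyl-anion equivalent in THF–HMPA occurs anti to the CH2OTES group, which sets C7 trans to C6 and brings in C8 as a masked aldehyde.

Step 3
Reactants: 4 (4S,5S)-4-(1,3-dithian-2-yl)-5-{[(triethylsilyl)oxy]methyl}oxolan-2-one
Product: 5 (2S,3S)-3-(1,3-dithian-2-yl)-5-oxooxolane-2-carbaldehyde
Conditions: (COCl)2, DMSO, CH2Cl2, −78 to −40 °C; Et3N, −78 to 0 °C
Reagents that add atoms: none
Why: Under Swern conditions a primary triethylsilyl ether is cleaved through the alkoxysulfonium salt and oxidised in one operation (oxidative desilylation, Swern oxidation), while thioacetal and lactone are inert.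

Step 4
Reactants: 5 (2S,3S)-3-(1,3-dithian-2-yl)-5-oxooxolane-2-carbaldehyde
Product: 6 methyl 2-{[(2S,3S)-3-(1,3-dithian-2-yl)-5-oxooxolan-2-yl](hydroxy)methyl}prop-2-enoate (both carbinol epimers)
Conditions: methyl acrylate (5 equiv), DABCO (1 equiv), 1,4-dioxane/H2O 1:1, rt
Reagents that add atoms: methyl acrylate C=CC(=O)OC
Why: The Morita–Baylis–Hillman reaction of the activated α-acyloxy aldehyde forms the C4–C5 bond and the acrylate; C5 is not controlled here because both epimers converge in step 12.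

Step 5
Reactants: 6 methyl 2-{[(2S,3S)-3-(1,3-dithian-2-yl)-5-oxooxolan-2-yl](hydroxy)methyl}prop-2-enoate
Product: 7 methyl 2-{(acetyloxy)[(2S,3S)-3-(1,3-dithian-2-yl)-5-oxooxolan-2-yl]methyl}prop-2-enoate (both epimers at the acetoxy carbon)
Conditions: Ac2O, pyridine, DMAP (5 mol %), CH2Cl2, 0 °C
Reagents that add atoms: acetic anhydride CC(=O)OC(C)=O
Why: Acetylation of the secondary allylic alcohol (esterification) installs the leaving group for later π-allyl formation.

Step 6
Reactants: 7 methyl 2-{(acetyloxy)[(2S,3S)-3-(1,3-dithian-2-yl)-5-oxooxolan-2-yl]methyl}prop-2-enoate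
Product: 8 methyl 2-{(acetyloxy)[(2S,3S)-3-formyl-5-oxooxolan-2-yl]methyl}prop-2-enoate (both epimers at the acetoxy carbon)
Conditions: MeI, CaCO3, MeCN/H2O 9:1, 40 °C
Reagents that add atoms: water O
Why: S-Methylation and hydrolysis (thioacetal cleavage) unmask the C8 aldehyde under near-neutral conditions that acrylate, acetate and lactone tolerate.

**West fragment**

Step 7
Reactants: 9 2-methylprop-2-en-1-ol
Product: 11 (S)-(2-methyloxiran-2-yl)methyl 4-methylbenzenesulfonate, via epoxy alcohol 10 (not isolated)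
Conditions: Ti(OiPr)4 (5 mol %), D-(−)-DIPT (6 mol %), t-BuOOH, 4 Å MS, CH2Cl2, −20 °C; then Et3N, DMAP (cat.), TsCl, −10 °C
Reagents that add atoms: tert-butyl hydroperoxide CC(C)(C)OO; 4-methylbenzenesulfonyl chloride Cc1ccc(cc1)S(Cl)(=O)=O
Why: Sharpless asymmetric epoxidation with the D-tartrate gives (R)-2-methylglycidol, which sets C10 and supplies the future ether oxygen; in situ tosylation avoids isolating the water-soluble epoxy alcohol.

Step 8
Reactants: 11 (S)-(2-methyloxiran-2-yl)methyl 4-methylbenzenesulfonate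
Product: 12 (S)-2-hydroxy-2-methylhept-6-en-1-yl 4-methylbenzenesulfonate
Conditions: allylMgCl, CuI (10 mol %), THF, −40 °C; aq. NH4Cl
Reagents that add atoms: allylmagnesium chloride C=CC[Mg]Cl
Why: Copper-catalysed Grignard opening (SN2) at the epoxide CH2 is faster than displacement of the neopentyl-type tosylate and leaves C10 untouched.

Step 9
Reactants: 12 (S)-2-hydroxy-2-methylhept-6-en-1-yl 4-methylbenzenesulfonate
Product: 13 (S)-2-(but-3-en-1-yl)-2-methyloxirane
Conditions: K2CO3, MeOH, 0 °C to rt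
Reagents that add atoms: none
Why: Intramolecular Williamson displacement of tosylate by the tertiary alkoxide re-forms an epoxide on the other CH2 without touching the stereocentre.

**Union and end game**

Step 10
Reactants: 13 (S)-2-(but-3-en-1-yl)-2-methyloxirane; 8 methyl 2-{(acetyloxy)[(2S,3S)-3-formyl-5-oxooxolan-2-yl]methyl}prop-2-enoate
Product: 16 methyl 2-{(acetyloxy)[(2S,3R)-3-[(3S)-1,3-dihydroxy-3-methylhept-6-en-1-yl]-5-oxooxolan-2-yl]methyl}prop-2-enoate (epimers at the acetoxy carbon and at the new carbinol), via dilithio alkoxide 14 (not isolated), via organocerium 15 (not isolated)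
Conditions: 13, Li powder, DTBB (10 mol %), THF, −78 °C; CeCl3, −78 °C; then 8, −78 °C; AcOH quench at −78 °C
Reagents that add atoms: none
Why: Arene-catalysed reductive lithiation cleaves the epoxide at the primary carbon to a β-oxido organolithium, and its organocerium derivative adds to the aldehyde (1,2-addition) without enolisation or attack on the esters; the C8 epimer mixture is removed in step 11.

Step 11
Reactants: 16 methyl 2-{(acetyloxy)[(2S,3R)-3-[(3S)-1,3-dihydroxy-3-methylhept-6-en-1-yl]-5-oxooxolan-2-yl]methyl}prop-2-enoate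
Product: 17 methyl 2-{(acetyloxy)[(2S,3S)-3-[(3S)-3-hydroxy-3-methylhept-6-enoyl]-5-oxooxolan-2-yl]methyl}prop-2-enoate (both epimers at the acetoxy carbon)
Conditions: Dess–Martin periodinane, pyridine, CH2Cl2, 0 °C
Reagents that add atoms: none
Why: Dess–Martin oxidation converts only the secondary C8 carbinol (the tertiary C10 alcohol cannot be oxidised) and merges the C8 epimers into one ketone.

Step 12
Reactants: 17 methyl 2-{(acetyloxy)[(2S,3S)-3-[(3S)-3-hydroxy-3-methylhept-6-enoyl]-5-oxooxolan-2-yl]methyl}prop-2-enoate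
Product: 18 ring B oxepanone (5R,6S,7S,10S): γ-lactone trans-fused at C6–C7 to an oxepan-8-one whose C5 carries C(=CH2)CO2Me and whose C10 carries CH3 and CH2CH2CH=CH2
Conditions: Pd2(dba)3·CHCl3 (5 mol %), dppf (12 mol %), 4 Å MS, toluene (5 mM), 40 °C
Reagents that add atoms: none
Why: Proposed new method: base-free ionisation of the MBH acetate by zerovalent palladium gives an electrophilic 2-(methoxycarbonyl)-π-allyl complex whose diastereomers interconvert by π–σ–π slippage at the CH2 terminus, so both acetate epimers pass through the chair-like transition state in which the tertiary C10 hydroxyl attacks C5 anti to palladium with the acrylate pseudo-equatorial and trans to the C6–O bond (seven-membered closure at C5 instead of nine-membered closure at CH2; acetate is the proton shuttle and no alkoxide is formed that could trigger retro-aldol or enolate C-allylation); the closest known reactions are the Tsuji–Trost etherification of MBH carbonates with phenols and primary alcohols and palladium-catalysed cycloetherification of hydroxy allylic acetates to five- and six-membered rings.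

Step 13
Reactants: 18 ring B oxepanone (5R,6S,7S,10S)
Product: 19 methyl (5R,6S,7S,10S)-5,10-epoxy-8-oxogermacr-3-en-12,6-olid-15-oate
Conditions: second-generation Grubbs catalyst RuCl2(H2IMes)(PCy3)(=CHPh) (10 mol %), toluene (2 mM), 80 °C
Reagents that add atoms: none
Why: Ring-closing metathesis of the butenyl alkene onto the 1,1-disubstituted acrylate (both arms cis on ring B) closes ring A as the trisubstituted enoate, whose geometry is fixed by the seven-membered ring.

Step 14
Reactants: 19 methyl (5R,6S,7S,10S)-5,10-epoxy-8-oxogermacr-3-en-12,6-olid-15-oate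
Product: 20 methyl (5R,6S,7R,8R,10S)-5,10-epoxy-8-hydroxygermacr-3-en-12,6-olid-15-oate
Conditions: NaBH4, CeCl3·7H2O, MeOH, −78 °C
Reagents that add atoms: none
Why: Luche 1,2-reduction leaves enoate and lactone alone; hydride is expected from the exo face (the side of the oxygen bridge, away from the cleft between the two seven-membered rings), placing the C8 hydroxyl cis to the C7–C11 bond.

Step 15
Reactants: 20 methyl (5R,6S,7R,8R,10S)-5,10-epoxy-8-hydroxygermacr-3-en-12,6-olid-15-oate
Product: 25 methyl (5R,6S,7R,8R,10S)-5,10-epoxy-8-hydroxygermacra-3,11(13)-dien-12,6-olid-15-oate, via TMS ether 21 (not isolated), via Mannich base 22 (not isolated), via methiodide 23 (not isolated), via silylated methylene lactone 24 (not isolated)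
Conditions: TMSCl, Et3N, CH2Cl2, 0 °C; then LiN(SiMe3)2, THF, −78 °C; Me2N=CH2+ I−, −78 °C to rt; MeI, THF, rt; aq. NaHCO3, EtOAc; aq. citric acid, THF, 0 °C
Reagents that add atoms: N,N-dimethylmethyleneiminium iodide C=[N+](C)C.[I-]; chlorotrimethylsilane C[Si](C)(C)Cl (carried only in 21 to 24); iodomethane CI (carried only in 23)
Why: Eschenmoser methylenation (lactone enolate Mannich reaction, N-methylation, E1cB loss of trimethylamine) installs C13; the transient silyl ether keeps the C8 alkoxide from relactonising onto C12.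

**Acid fragment**

Step 16
Reactants: 26 (E)-2-methylbut-2-enoic acid (tiglic acid)
Product: 27 (E)-2-methylbut-2-en-1-ol
Conditions: LiAlH4, Et2O, 0 °C to rt; H2O
Reagents that add atoms: none
Why: Hydride reduction of the conjugated acid proceeds 1,2 to the allylic alcohol and keeps the E geometry.

Step 17
Reactants: 27 (E)-2-methylbut-2-en-1-ol
Product: 28 [(2R,3R)-2,3-dimethyloxiran-2-yl]methanol
Conditions: Ti(OiPr)4 (10 mol %), D-(−)-DIPT (12 mol %), t-BuOOH, 4 Å MS, CH2Cl2, −20 °C
Reagents that add atoms: tert-butyl hydroperoxide CC(C)(C)OO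
Why: Sharpless asymmetric epoxidation with the D-tartrate sets both side-chain stereocentres, and syn oxygen transfer to the E alkene keeps the two methyl groups cis.

Step 18
Reactants: 28 [(2R,3R)-2,3-dimethyloxiran-2-yl]methanol
Product: 29 (2S,3R)-2,3-dimethyloxirane-2-carbaldehyde
Conditions: TEMPO (10 mol %), PhI(OAc)2, CH2Cl2, rt
Reagents that add atoms: none
Why: Oxoammonium (TEMPO) oxidation stops at the aldehyde and does not open the epoxide; the descriptor at C2 changes by priority only.

Step 19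
Reactants: 29 (2S,3R)-2,3-dimethyloxirane-2-carbaldehyde
Product: 30 (2S,3R)-2,3-dimethyloxirane-2-carboxylic acid
Conditions: NaClO2, NaH2PO4, 2-methylbut-2-ene, t-BuOH/H2O, 0 °C
Reagents that add atoms: sodium chlorite [Na+].[O-]Cl=O
Why: Pinnick oxidation gives the acid under buffered conditions; the quaternary α-carbon cannot epimerise.

**Final coupling**

Step 20
Reactants: 25 methyl (5R,6S,7R,8R,10S)-5,10-epoxy-8-hydroxygermacra-3,11(13)-dien-12,6-olid-15-oate; 30 (2S,3R)-2,3-dimethyloxirane-2-carboxylic acid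
Product: 32 methyl (5R,6S,7R,8R,10S)-8-{[(2S,3R)-2,3-dimethyloxirane-2-carbonyl]oxy}-5,10-epoxygermacra-3,11(13)-dien-12,6-olid-15-oate (CNP0240298.1), via mixed anhydride 31 (not isolated)
Conditions: 30, 2,4,6-trichlorobenzoyl chloride, Et3N, THF, rt; then 25, DMAP, toluene, rt to 40 °C
Reagents that add atoms: none
Why: Yamaguchi esterification acylates the hindered C8 hydroxyl with retention at C8 and in the acid, and the α-methylene lactone tolerates DMAP acylation.

**Compound list**
1 | (S)-5-(hydroxymethyl)furan-2(5H)-one | O=C1O[C@H](CO)C=C1 | starting material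
2 | (S)-5-{[(triethylsilyl)oxy]methyl}furan-2(5H)-one | O=C1O[C@H](CO[Si](CC)(CC)CC)C=C1 | intermediate
3 | lithium enolate of 4 (lithium (4S,5S)-4-(1,3-dithian-2-yl)-5-{[(triethylsilyl)oxy]methyl}-4,5-dihydrofuran-2-olate) | C1=C([O-])O[C@H](CO[Si](CC)(CC)CC)[C@H]1C1SCCCS1.[Li+] | intermediate
4 | (4S,5S)-4-(1,3-dithian-2-yl)-5-{[(triethylsilyl)oxy]methyl}oxolan-2-one | C1C(=O)O[C@H](CO[Si](CC)(CC)CC)[C@H]1C1SCCCS1 | intermediate
5 | (2S,3S)-3-(1,3-dithian-2-yl)-5-oxooxolane-2-carbaldehyde | C1C(=O)O[C@H](C=O)[C@H]1C1SCCCS1 | intermediate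
6 | methyl 2-{[(2S,3S)-3-(1,3-dithian-2-yl)-5-oxooxolan-2-yl](hydroxy)methyl}prop-2-enoate (carbinol epimers) | C1C(=O)O[C@H](C(O)C(=C)C(=O)OC)[C@H]1C1SCCCS1 | intermediate
7 | methyl 2-{(acetyloxy)[(2S,3S)-3-(1,3-dithian-2-yl)-5-oxooxolan-2-yl]methyl}prop-2-enoate (epimers at the acetoxy carbon) | C1C(=O)O[C@H](C(OC(C)=O)C(=C)C(=O)OC)[C@H]1C1SCCCS1 | intermediate
8 | methyl 2-{(acetyloxy)[(2S,3S)-3-formyl-5-oxooxolan-2-yl]methyl}prop-2-enoate (epimers at the acetoxy carbon) | C1C(=O)O[C@H](C(OC(C)=O)C(=C)C(=O)OC)[C@H]1C=O | intermediate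
9 | 2-methylprop-2-en-1-ol | C=C(C)CO | starting material
10 | (R)-(2-methyloxiran-2-yl)methanol | C[C@@]1(CO)CO1 | intermediate
11 | (S)-(2-methyloxiran-2-yl)methyl 4-methylbenzenesulfonate | C[C@@]1(COS(=O)(=O)c2ccc(C)cc2)CO1 | intermediate
12 | (S)-2-hydroxy-2-methylhept-6-en-1-yl 4-methylbenzenesulfonate | C=CCC[C@@](O)(C)COS(=O)(=O)c1ccc(C)cc1 | intermediate
13 | (S)-2-(but-3-en-1-yl)-2-methyloxirane | C=CCC[C@@]1(C)CO1 | intermediate
14 | dilithio alkoxide LiCH2–C(CH3)(OLi)–CH2CH2CH=CH2 (configuration of 13 retained) | [Li]C[C@](C)(CCC=C)O[Li] | intermediate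
15 | organocerium Cl2CeCH2–C(CH3)(OLi)–CH2CH2CH=CH2 (configuration of 13 retained) | Cl[Ce](Cl)C[C@](C)(CCC=C)O[Li] | intermediate
16 | methyl 2-{(acetyloxy)[(2S,3R)-3-[(3S)-1,3-dihydroxy-3-methylhept-6-en-1-yl]-5-oxooxolan-2-yl]methyl}prop-2-enoate (epimers at the acetoxy carbon and at the new carbinol) | C1C(=O)O[C@H](C(OC(C)=O)C(=C)C(=O)OC)[C@H]1C(O)C[C@](C)(CCC=C)O | intermediate
17 | methyl 2-{(acetyloxy)[(2S,3S)-3-[(3S)-3-hydroxy-3-methylhept-6-enoyl]-5-oxooxolan-2-yl]methyl}prop-2-enoate (epimers at the acetoxy carbon) | C1C(=O)O[C@H](C(OC(C)=O)C(=C)C(=O)OC)[C@H]1C(=O)C[C@](C)(CCC=C)O | intermediate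
18 | ring B oxepanone (5R,6S,7S,10S): lactone trans-fused to oxepan-8-one; C5 bears C(=CH2)CO2Me, C10 bears CH3 and but-3-enyl | C1C(=O)O[C@H]2[C@H]1C(=O)C[C@](C)(CCC=C)O[C@@H]2C(=C)C(=O)OC | intermediate
19 | methyl (5R,6S,7S,10S)-5,10-epoxy-8-oxogermacr-3-en-12,6-olid-15-oate | C1C(=O)O[C@H]2[C@H]1C(=O)C[C@]1(C)CCC=C(C(=O)OC)[C@H]2O1 | intermediate
20 | methyl (5R,6S,7R,8R,10S)-5,10-epoxy-8-hydroxygermacr-3-en-12,6-olid-15-oate | C1C(=O)O[C@H]2[C@H]1[C@H](O)C[C@]1(C)CCC=C(C(=O)OC)[C@H]2O1 | intermediate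
21 | 8-O-trimethylsilyl ether of 20 | C1C(=O)O[C@H]2[C@H]1[C@H](O[Si](C)(C)C)C[C@]1(C)CCC=C(C(=O)OC)[C@H]2O1 | intermediate
22 | 11-[(dimethylamino)methyl] Mannich base of 21 (C11 epimers) | CN(C)CC1C(=O)O[C@H]2[C@H]1[C@H](O[Si](C)(C)C)C[C@]1(C)CCC=C(C(=O)OC)[C@H]2O1 | intermediate
23 | trimethylammonium iodide (methiodide) of 22 | C[N+](C)(C)CC1C(=O)O[C@H]2[C@H]1[C@H](O[Si](C)(C)C)C[C@]1(C)CCC=C(C(=O)OC)[C@H]2O1.[I-] | intermediate
24 | 8-O-trimethylsilyl ether of 25 | C=C1C(=O)O[C@H]2[C@H]1[C@H](O[Si](C)(C)C)C[C@]1(C)CCC=C(C(=O)OC)[C@H]2O1 | intermediate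
25 | methyl (5R,6S,7R,8R,10S)-5,10-epoxy-8-hydroxygermacra-3,11(13)-dien-12,6-olid-15-oate | C=C1C(=O)O[C@H]2[C@H]1[C@H](O)C[C@]1(C)CCC=C(C(=O)OC)[C@H]2O1 | intermediate
26 | (E)-2-methylbut-2-enoic acid (tiglic acid) | C/C=C(\C)C(=O)O | starting material
27 | (E)-2-methylbut-2-en-1-ol | C/C=C(\C)CO | intermediate
28 | [(2R,3R)-2,3-dimethyloxiran-2-yl]methanol | OC[C@@]1(C)O[C@@H]1C | intermediate
29 | (2S,3R)-2,3-dimethyloxirane-2-carbaldehyde | O=C[C@@]1(C)O[C@@H]1C | intermediate
30 | (2S,3R)-2,3-dimethyloxirane-2-carboxylic acid | OC(=O)[C@@]1(C)O[C@@H]1C | intermediate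
31 | (2S,3R)-2,3-dimethyloxirane-2-carboxylic 2,4,6-trichlorobenzoic anhydride | O=C(OC(=O)[C@@]1(C)O[C@@H]1C)c1c(Cl)cc(Cl)cc1Cl | intermediate
32 | methyl (5R,6S,7R,8R,10S)-8-{[(2S,3R)-2,3-dimethyloxirane-2-carbonyl]oxy}-5,10-epoxygermacra-3,11(13)-dien-12,6-olid-15-oate (CNP0240298.1) | C=C1C(=O)O[C@H]2[C@H]1[C@H](OC(=O)[C@@]1(C)O[C@@H]1C)C[C@]1(C)CCC=C(C(=O)OC)[C@H]2O1 | target

**Step count and risks**

Total step count: 20. Longest linear sequence: 13 (steps 1–6, 10–15 and 20); the West branch (steps 7–9) and the acid branch (steps 16–19) run in parallel.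

Three steps most likely to fail:

Step 12 (the new palladium cyclo-etherification). The risks are a slow seven-membered closure by a neutral tertiary alcohol, β-acyloxy elimination from the σ-allyl form, and return of acetate. The fallback sets out from 17 and comes back at 18 using known ionic chemistry instead of palladium. LiBr in THF/acetone converts the MBH acetate by SN2′ displacement into the rearranged (Z)-2-(bromomethyl)enoate F1. Silver triflate (AgOTf) with 2,6-di-tert-butyl-4-methylpyridine in CH2Cl2 at −20 °C then drives a silver-assisted Williamson-type O-alkylation of the tertiary hydroxyl. Ring size again directs attack to C5 (seven-membered) and not to the CH2 end (nine-membered), giving 18.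

Step 10 (β-oxido organocerium addition to the sensitive β-acyloxy aldehyde). The risks are β-elimination of the organometallic, lactone attack, and translactonisation of the C8 alkoxide. The fallback sets out from 13 (with 2) and comes back at 17 by the classical, less convergent dithiane linchpin order. Epoxide 13 is opened at CH2 by 2-lithio-1,3-dithiane to give the hydroxy dithiane F2. Its dianion (n-BuLi, THF–HMPA) adds 1,4 to butenolide 2, anti to the silyloxymethyl group, to give the lactone dithiane F3. Direct Swern oxidation of the primary silyl ether gives the aldehyde F4, the MBH reaction with methyl acrylate gives the allylic alcohol F5, and Ac2O/pyridine gives the acetate F6. MeI/CaCO3 hydrolysis of the dithiane then releases ketone 17.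

Step 14 (facial selectivity of the C8 ketone reduction in the bridged bicycle). If hydride arrives from the other face, the product is the 8-epimeric alcohol. The fallback sets out from 19 and comes back at 20 by inversion instead of direct reduction. The same reduction gives the 8-epi alcohol F7. Mitsunobu reaction with chloroacetic acid (PPh3, DIAD, toluene) inverts C8 to the chloroacetate F8, which thiourea/NaHCO3 in EtOH cleaves under near-neutral conditions to 20 without disturbing the lactone.

**Further compounds**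
F1 | step 12 | methyl (2Z)-2-(bromomethyl)-3-{(2R,3S)-3-[(3S)-3-hydroxy-3-methylhept-6-enoyl]-5-oxooxolan-2-yl}prop-2-enoate | C1C(=O)O[C@H](/C=C(\CBr)C(=O)OC)[C@H]1C(=O)C[C@](C)(CCC=C)O
F2 | step 10 | (S)-1-(1,3-dithian-2-yl)-2-methylhept-6-en-2-ol | C1(SCCCS1)C[C@](C)(CCC=C)O
F3 | step 10 | (4S,5S)-4-{2-[(2S)-2-hydroxy-2-methylhept-6-en-1-yl]-1,3-dithian-2-yl}-5-{[(triethylsilyl)oxy]methyl}oxolan-2-one | C1C(=O)O[C@H](CO[Si](CC)(CC)CC)[C@H]1C1(SCCCS1)C[C@](C)(CCC=C)O
F4 | step 10 | (2S,3S)-3-{2-[(2S)-2-hydroxy-2-methylhept-6-en-1-yl]-1,3-dithian-2-yl}-5-oxooxolane-2-carbaldehyde | C1C(=O)O[C@H](C=O)[C@H]1C1(SCCCS1)C[C@](C)(CCC=C)O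
F5 | step 10 | methyl 2-{hydroxy[(2S,3S)-3-{2-[(2S)-2-hydroxy-2-methylhept-6-en-1-yl]-1,3-dithian-2-yl}-5-oxooxolan-2-yl]methyl}prop-2-enoate (carbinol epimers) | C1C(=O)O[C@H](C(O)C(=C)C(=O)OC)[C@H]1C1(SCCCS1)C[C@](C)(CCC=C)O
F6 | step 10 | methyl 2-{(acetyloxy)[(2S,3S)-3-{2-[(2S)-2-hydroxy-2-methylhept-6-en-1-yl]-1,3-dithian-2-yl}-5-oxooxolan-2-yl]methyl}prop-2-enoate (epimers at the acetoxy carbon) | C1C(=O)O[C@H](C(OC(C)=O)C(=C)C(=O)OC)[C@H]1C1(SCCCS1)C[C@](C)(CCC=C)O
F7 | step 14 | methyl (5R,6S,7R,8S,10S)-5,10-epoxy-8-hydroxygermacr-3-en-12,6-olid-15-oate (8-epimer of 20) | C1C(=O)O[C@H]2[C@H]1[C@@H](O)C[C@]1(C)CCC=C(C(=O)OC)[C@H]2O1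
F8 | step 14 | 8-O-chloroacetate of 20 (C8 configured as in 20) | C1C(=O)O[C@H]2[C@H]1[C@H](OC(=O)CCl)C[C@]1(C)CCC=C(C(=O)OC)[C@H]2O1
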